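**Plan**

1. Numbering (germacrane type): ring C1–C10 with C1=C10 and C4=C5, C11 lactone α-carbon, C12 lactone carbonyl, C13 exocyclic CH2, C14 formyl carbon on C10, C15 acetoxymethyl carbon on C4. The enabling feature is the α-methylene-γ-butyrolactone O–C6–C7–C11(=C13H2)–C12(=O) fused at C6–C7 to the ten-membered ring: it is a terminal allene (C13=C11=C7), CO2 (C12) and an enal carbonyl (C6=O) in disguise.
2. Retrosynthesis: (a) cut C11–C12 and C6–C7 together (the O6–C12 bond goes with them) to the open-chain allenyl enal 24 plus CO2; (b) cut C1=C10 (Horner–Wadsworth–Emmons) into phosphono lactone 17 (C7–C10, C14) and α-silyloxy aldehyde 10 (C1–C6, C15); (c) cut C3–C4 of 10 (alkenyl copper/epoxide) and make the allene from an alkyne and formaldehyde.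
3. Forward: 10 and 17 are made separately and joined as the (E)-alkylidene lactone 18, a temporary ring that fixes the C1=C10 geometry and is then reduced to the C14/C8 diol. Alkyne to allene and C6 to the enal follow; the nickel-mediated allene/CO2/enal coupling then closes the ten-membered ring and, after dehydration in the same operation, the γ-lactone. Esterification, desilylation and C14 oxidation finish.
4. Stereochemistry: C2 from methyl (S)-glycidate; C8 from asymmetric transfer hydrogenation of ynone 13; C7 and C6 arise in the key step under control of C8 (A(1,3) strain) and the cyclic allyl-transfer transition state. C4=C5 comes from anti-hydroalumination/iodination of a butynediol ether, C1=C10 from the E-selective olefination.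
5. Protecting groups: only ethers at the key step (PMB on O8/O15 for the later esters, TBS on O2/O14 for the final diol, TES on O6 for the aldehyde).

Key step: step 16

Remark: the SMILES is read as the trans-fused 6,12-olide with (2S,6R,7R,8R) configuration and both ring alkenes cis within the ring (CIP E, because C14 and C15 carry oxygen); the numbering above is used for all intermediates.

**Route**

Step 1
Reactants: 1 2-butyne-1,4-diol
Product: 2 4-[(4-methoxybenzyl)oxy]but-2-yn-1-ol
Conditions: 1 (3 equiv), NaH (1 equiv), PMBCl (1 equiv), n-Bu4NI (cat.), THF/DMF, 0 °C → rt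
Reagents that add atoms: 4-methoxybenzyl chloride COc1ccc(CCl)cc1
Why: Williamson etherification with the diol in excess should stop at the mono-PMB ether and leaves one propargylic hydroxyl to direct step 2.

Step 2
Reactants: 2 4-[(4-methoxybenzyl)oxy]but-2-yn-1-ol
Product: 4 (Z)-3-iodo-4-[(4-methoxybenzyl)oxy]but-2-en-1-ol, via cyclic alkenylalanate 3 (not isolated)
Conditions: NaAlH2(OCH2CH2OMe)2, THF, 0 °C; EtOAc; then I2, −78 °C → −20 °C
Reagents that add atoms: iodine II
Why: Hydroxyl-directed anti-hydroalumination of the propargylic alcohol puts aluminium on skeleton C4 and hydrogen on C5 trans to it, and iodinolysis with retention should give the alkenyl iodide in which iodine (the place of the later C3) is cis to C6, the low temperature holding back β-elimination of the PMB ether.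

Step 3
Reactants: 4 (Z)-3-iodo-4-[(4-methoxybenzyl)oxy]but-2-en-1-ol
Product: 5 (Z)-triethyl({3-iodo-4-[(4-methoxybenzyl)oxy]but-2-en-1-yl}oxy)silane
Conditions: TESCl, imidazole, CH2Cl2, 0 °C
Reagents that add atoms: chlorotriethylsilane CC[Si](Cl)(CC)CC
Why: Standard silylation; the primary TES ether should survive the organometallic and hydride steps and is the only silyl ether that step 15 converts into the aldehyde.

Step 4
Reactants: 5 (Z)-triethyl({3-iodo-4-[(4-methoxybenzyl)oxy]but-2-en-1-yl}oxy)silane; 6 methyl (S)-oxirane-2-carboxylate (methyl (S)-glycidate)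
Product: 8 methyl (2S,4E)-2-hydroxy-4-{[(4-methoxybenzyl)oxy]methyl}-6-[(triethylsilyl)oxy]hex-4-enoate, via alkenylmagnesium chloride 7 (not isolated)
Conditions: 5, i-PrMgCl·LiCl, THF, −20 °C; then CuI (10 mol%), 6, −40 °C → −20 °C
Reagents that add atoms: none
Why: Iodine–magnesium exchange gives a configurationally stable alkenyl Grignard reagent whose copper-catalysed SN2 opening of the epoxide at its CH2 terminus forms C3–C4 with retention of the alkene geometry, C2 (S) coming unchanged from the chiral-pool glycidate.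

Step 5
Reactants: 8 methyl (2S,4E)-2-hydroxy-4-{[(4-methoxybenzyl)oxy]methyl}-6-[(triethylsilyl)oxy]hex-4-enoate
Product: 9 methyl (2S,4E)-2-[(tert-butyldimethylsilyl)oxy]-4-{[(4-methoxybenzyl)oxy]methyl}-6-[(triethylsilyl)oxy]hex-4-enoate
Conditions: TBSCl, imidazole, DMF, rt
Reagents that add atoms: tert-butylchlorodimethylsilane CC(C)(C)[Si](C)(C)Cl
Why: Silylation of the α-hydroxy ester protects O2 as the robust ether that is kept until step 20.

Step 6
Reactants: 9 methyl (2S,4E)-2-[(tert-butyldimethylsilyl)oxy]-4-{[(4-methoxybenzyl)oxy]methyl}-6-[(triethylsilyl)oxy]hex-4-enoate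
Product: 10 (2S,4E)-2-[(tert-butyldimethylsilyl)oxy]-4-{[(4-methoxybenzyl)oxy]methyl}-6-[(triethylsilyl)oxy]hex-4-enal
Conditions: i-Bu2AlH (1.1 equiv), CH2Cl2, −78 °C
Reagents that add atoms: none
Why: Partial reduction of the α-silyloxy methyl ester through the stable tetrahedral aluminate should stop at the aldehyde without touching C2.

Step 7
Reactants: 11 methyl 4-chloro-4-oxobutanoate; 12 bis(trimethylsilyl)acetylene
Product: 13 methyl 4-oxo-6-(trimethylsilyl)hex-5-ynoate
Conditions: AlCl3, CH2Cl2, 0 °C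
Reagents that add atoms: none
Why: Friedel–Crafts-type acylation of the bis-silyl alkyne (ipso-substitution of one C–Si bond by the acylium ion) should give the silyl ynone, which is deactivated towards a second acylation.

Step 8
Reactants: 13 methyl 4-oxo-6-(trimethylsilyl)hex-5-ynoate
Product: 15 (5R)-5-[(trimethylsilyl)ethynyl]dihydrofuran-2(3H)-one, via hydroxy ester 14 (not isolated)
Conditions: Ru[(R,R)-TsNCHPhCHPhNH](p-cymene) (1 mol%), i-PrOH, rt; then TsOH·H2O (cat.), CH2Cl2, rt
Reagents that add atoms: none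
Why: Noyori-type asymmetric transfer hydrogenation of the α,β-acetylenic ketone sets C8, the (R,R)-catalyst being expected to give the (R)-propargylic alcohol by analogy with its sense for alkynyl alkyl ketones, and acid then closes the γ-lactone.

Step 9
Reactants: 15 (5R)-5-[(trimethylsilyl)ethynyl]dihydrofuran-2(3H)-one
Product: 17 diethyl {(5R)-2-oxo-5-[(trimethylsilyl)ethynyl]tetrahydrofuran-3-yl}phosphonate (C3 epimers), via phosphonite 16 (not isolated)
Conditions: LiN(i-Pr)2, THF, −78 °C; ClP(OEt)2, −78 °C → rt; then H2O2 (30% aq.), 0 °C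
Reagents that add atoms: diethyl chlorophosphite CCOP(Cl)OCC; hydrogen peroxide OO
Why: C-phosphinylation of the lactone enolate and oxidation at phosphorus should give the α-phosphono lactone, whose uncontrolled C3 centre disappears in step 10.

Step 10
Reactants: 17 diethyl {(5R)-2-oxo-5-[(trimethylsilyl)ethynyl]tetrahydrofuran-3-yl}phosphonate; 10 (2S,4E)-2-[(tert-butyldimethylsilyl)oxy]-4-{[(4-methoxybenzyl)oxy]methyl}-6-[(triethylsilyl)oxy]hex-4-enal
Product: 18 (3E,5R)-3-[(2S,4E)-2-[(tert-butyldimethylsilyl)oxy]-4-{[(4-methoxybenzyl)oxy]methyl}-6-[(triethylsilyl)oxy]hex-4-en-1-ylidene]-5-[(trimethylsilyl)ethynyl]dihydrofuran-2(3H)-one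
Conditions: 17, LiCl, DBU, MeCN, 0 °C; then 10, 0 °C → rt
Reagents that add atoms: none
Why: Horner–Wadsworth–Emmons olefination under mild LiCl/amine conditions should give the (E)-alkylidene lactone (C2 trans to C14=O and therefore cis to C9, as the ring needs) without epimerizing the α-silyloxy aldehyde.

Step 11
Reactants: 18 (E)-alkylidene lactone
Product: 19 (2S,8R)-diol Me3Si–C≡C–CH(OH)–CH2–C(CH2OH)=CH–CH(OTBS)–CH2–C(CH2OPMB)=CH–CH2OTES (C9/C2 cis on C10=C1; C3/C6 cis on C4=C5)
Conditions: i-Bu2AlH (4 equiv), CH2Cl2, −78 °C → 0 °C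
Reagents that add atoms: none
Why: 1,2-Reduction of the lactone to the 1,4-diol removes the temporary ring and frees a primary allylic (O14) and a secondary propargylic (O8) hydroxyl that can be told apart.

Step 12
Reactants: 19 (2S,8R)-diol
Product: 20 C14 TBS ether Me3Si–C≡C–CH(OH)–CH2–C(CH2OTBS)=CH–CH(OTBS)–CH2–C(CH2OPMB)=CH–CH2OTES
Conditions: TBSCl (1.05 equiv), imidazole, CH2Cl2, −20 °C → 0 °C
Reagents that add atoms: tert-butylchlorodimethylsilane CC(C)(C)[Si](C)(C)Cl
Why: The unhindered primary allylic hydroxyl should be silylated much faster than the secondary propargylic one (steric selectivity of silyl chloride/imidazole).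

Step 13
Reactants: 20 C14 TBS ether
Product: 22 terminal alkyne HC≡C–CH(OPMB)–CH2–C(CH2OTBS)=CH–CH(OTBS)–CH2–C(CH2OPMB)=CH–CH2OTES, via silyl alkyne ether 21 (not isolated)
Conditions: NaH, PMBBr, n-Bu4NI (cat.), THF/DMF, 0 °C → rt; then MeOH, K2CO3 (cat.), 0 °C → rt
Reagents that add atoms: 4-methoxybenzyl bromide COc1ccc(CBr)cc1
Why: Williamson etherification of O8 followed in the same flask by methanolysis of the alkynyl C–Si bond should give the terminal alkyne; an ether at O8 is chosen so that nothing can leave from C8 in step 16.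

Step 14
Reactants: 22 terminal alkyne
Product: 23 terminal allene H2C=C=CH–CH(OPMB)–CH2–C(CH2OTBS)=CH–CH(OTBS)–CH2–C(CH2OPMB)=CH–CH2OTES
Conditions: (CH2O)n, CuI (0.5 equiv), Cy2NH, dioxane, reflux
Reagents that add atoms: paraformaldehyde (as formaldehyde) C=O
Why: Crabbé homologation (Mannich reaction of the copper acetylide, then 1,5-hydride shift and loss of the imine) turns the terminal alkyne into the terminal allene C13=C11=C7 without touching C8.

Step 15
Reactants: 23 terminal allene
Product: 24 allenyl enal H2C=C=CH–CH(OPMB)–CH2–C(CH2OTBS)=CH–CH(OTBS)–CH2–C(CH2OPMB)=CH–CHO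
Conditions: (COCl)2, DMSO, CH2Cl2, −78 °C → −30 °C; then Et3N, −78 °C → 0 °C
Reagents that add atoms: none
Why: Swern oxidation applied directly to the primary TES ether (chloride-assisted Si–O exchange to the alkoxysulfonium salt, then ylide fragmentation) should give the enal while TBS and PMB ethers stay, under conditions that do not isomerize C4=C5.

Step 16
Reactants: 24 allenyl enal
Product: 27 (2S,6R,7R,8R)-8,15-bis(PMB-oxy)-2,14-bis(TBS-oxy) trans-fused ten-membered 6,12-olide, via allylnickel carboxylate 25 (not isolated), via seco acid 26 (not isolated)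
Conditions: Ni(cod)2 (1.5 equiv), DBU (3 equiv), CO2 (1 atm), THF, 0 °C, slow addition of 24 (final 2 mM), then rt; 0.5 M HCl, 0 °C; then DIC, DMAP (cat.), CH2Cl2, 0 °C → rt
Reagents that add atoms: carbon dioxide O=C=O
Why: Proposed new method: zerovalent nickel couples the terminal C11=C13 π-bond of the allene with CO2 (C11–C12 bond) to the η3/η1-allylnickel carboxylate 25, whose substituted terminus C7 adds through a six-membered cyclic transition state to the nickel-bound C6 aldehyde of the same chain (C6–C7 bond); acid releases seco acid 26, which DIC closes with retention at C6. The closest known reaction type is the Ni(cod)2/DBU-mediated sequential addition of CO2 and an aldehyde to a terminal allene (also in its ring-forming version on short allenyl aldehydes), joined here to the kind of intramolecular allyl-metal addition to a C6 enal by which CrCl2 closes germacrane ten-membered rings. The ten-membered carbocycle closes by 10-exo-trig addition of the allyl terminus to the carbonyl (overall a three-component [2+2+1]-type union of C7=C11, CO2 and C6=O), the γ-lactone by 5-exo-trig acyl substitution. C7 is controlled by C8: A(1,3) strain against the fully substituted C11 keeps H8 in the allyl plane, the ring bond C8–C9 lies anti to the forming bond and the PMB ether outside, so that C6 enters on the face that gives the 7,8 arrangement of the target; C6 is controlled by the chair-like transition state, in which C5 and C8 are both pseudo-equatorial on the σ-allyl isomer with C8 trans to C13 (reached by η3–η1 equilibration), giving the 6,7-anti seco acid and hence the trans-fused lactone. The step needs γ- over α-attack of the allyl unit (cyclic transition state; ten- and not twelve-membered ring), 1,2-addition to the enal, carboxylation of the allene ahead of nickel–enal chemistry (CO2 atmosphere, 0 °C, slow addition at high dilution) and no ionizable allylic ester (hence ethers at O8 and O15).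

Step 17
Reactants: 27 bis-PMB bis-TBS macrolactone
Product: 28 8,15-diol (2,14-bis-TBS ether)
Conditions: DDQ, CH2Cl2/pH 7 buffer, 0 °C → rt
Reagents that add atoms: none
Why: Oxidative PMB cleavage (hydride abstraction by DDQ and hydrolysis of the oxocarbenium ion) should free O8 and O15 together and leave the TBS ethers and the α-methylene lactone.

Step 18
Reactants: 28 8,15-diol
Product: 29 15-acetate 8-alcohol (2,14-bis-TBS ether)
Conditions: AcCl (1.1 equiv), 2,4,6-collidine, CH2Cl2, −78 °C
Reagents that add atoms: acetyl chloride CC(Cl)=O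
Why: Kinetic acylation with a hindered pyridine base should take the primary allylic O15 in preference to the secondary O8 next to the ring fusion.

Step 19
Reactants: 29 15-acetate 8-alcohol
Product: 30 15-acetate 8-isovalerate (2,14-bis-TBS ether)
Conditions: isovaleric anhydride, DMAP (cat.), Et3N, CH2Cl2, rt
Reagents that add atoms: isovaleric anhydride CC(C)CC(=O)OC(=O)CC(C)C
Why: DMAP-catalysed acylation (Steglich type) should esterify the remaining secondary O8 with retention.

Step 20
Reactants: 30 15-acetate 8-isovalerate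
Product: 31 2,14-diol (15-acetate 8-isovalerate)
Conditions: HF·pyridine, pyridine, THF, 0 °C → rt
Reagents that add atoms: none
Why: Buffered fluoride-mediated desilylation should remove both TBS ethers without acyl migration or addition to the α-methylene lactone.

Step 21
Reactants: 31 2,14-diol
Product: 32 CNP0524123.1 (target)
Conditions: TEMPO (cat.), PhI(OAc)2, CH2Cl2, rt
Reagents that add atoms: none
Why: Oxoammonium (TEMPO) oxidation is strongly selective for the primary allylic O14 over the secondary allylic O2 and should stop at the (E)-enal, which cannot close to a lactol with O2.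

**Compound list**

1 | 2-butyne-1,4-diol | OCC#CCO | starting material
2 | 4-[(4-methoxybenzyl)oxy]but-2-yn-1-ol | OCC#CCOCc1ccc(OC)cc1 | intermediate
3 | sodium cyclic alkenylalanate from 2 (not isolated) | [Na+].COCCO[Al-]1(OCCOC)OCC=C1COCc2ccc(OC)cc2 | intermediate
4 | (Z)-3-iodo-4-[(4-methoxybenzyl)oxy]but-2-en-1-ol | OC/C=C(\I)COCc1ccc(OC)cc1 | intermediate
5 | (Z)-triethyl({3-iodo-4-[(4-methoxybenzyl)oxy]but-2-en-1-yl}oxy)silane | CC[Si](CC)(CC)OC/C=C(\I)COCc1ccc(OC)cc1 | intermediate
6 | methyl (S)-oxirane-2-carboxylate | COC(=O)[C@@H]1CO1 | starting material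
7 | alkenylmagnesium chloride from 5 (not isolated) | Cl[Mg]/C(COCc1ccc(OC)cc1)=C\CO[Si](CC)(CC)CC | intermediate
8 | methyl (2S,4E)-2-hydroxy-4-{[(4-methoxybenzyl)oxy]methyl}-6-[(triethylsilyl)oxy]hex-4-enoate | COC(=O)[C@@H](O)C/C(COCc1ccc(OC)cc1)=C\CO[Si](CC)(CC)CC | intermediate
9 | methyl (2S,4E)-2-[(tert-butyldimethylsilyl)oxy]-4-{[(4-methoxybenzyl)oxy]methyl}-6-[(triethylsilyl)oxy]hex-4-enoate | COC(=O)[C@@H](O[Si](C)(C)C(C)(C)C)C/C(COCc1ccc(OC)cc1)=C\CO[Si](CC)(CC)CC | intermediate
10 | (2S,4E)-2-[(tert-butyldimethylsilyl)oxy]-4-{[(4-methoxybenzyl)oxy]methyl}-6-[(triethylsilyl)oxy]hex-4-enal | O=C[C@@H](O[Si](C)(C)C(C)(C)C)C/C(COCc1ccc(OC)cc1)=C\CO[Si](CC)(CC)CC | intermediate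
11 | methyl 4-chloro-4-oxobutanoate | COC(=O)CCC(Cl)=O | starting material
12 | bis(trimethylsilyl)acetylene | C[Si](C)(C)C#C[Si](C)(C)C | starting material
13 | methyl 4-oxo-6-(trimethylsilyl)hex-5-ynoate | COC(=O)CCC(=O)C#C[Si](C)(C)C | intermediate
14 | methyl (4R)-4-hydroxy-6-(trimethylsilyl)hex-5-ynoate (not isolated) | COC(=O)CC[C@@H](O)C#C[Si](C)(C)C | intermediate
15 | (5R)-5-[(trimethylsilyl)ethynyl]dihydrofuran-2(3H)-one | O=C1CC[C@H](C#C[Si](C)(C)C)O1 | intermediate
16 | diethyl {(5R)-2-oxo-5-[(trimethylsilyl)ethynyl]tetrahydrofuran-3-yl}phosphonite, C3 epimers (not isolated) | CCOP(OCC)C1C[C@H](C#C[Si](C)(C)C)OC1=O | intermediate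
17 | diethyl {(5R)-2-oxo-5-[(trimethylsilyl)ethynyl]tetrahydrofuran-3-yl}phosphonate, C3 epimers | CCOP(=O)(OCC)C1C[C@H](C#C[Si](C)(C)C)OC1=O | intermediate
18 | (3E,5R)-3-[(2S,4E)-2-[(tert-butyldimethylsilyl)oxy]-4-{[(4-methoxybenzyl)oxy]methyl}-6-[(triethylsilyl)oxy]hex-4-en-1-ylidene]-5-[(trimethylsilyl)ethynyl]dihydrofuran-2(3H)-one | O=C1O[C@@H](C#C[Si](C)(C)C)C/C1=C\[C@@H](O[Si](C)(C)C(C)(C)C)C/C(COCc2ccc(OC)cc2)=C\CO[Si](CC)(CC)CC | intermediate
19 | (2S,8R) open-chain diol: 8-OH, 14-OH, 2-OTBS, 15-OPMB, 6-OTES, C7≡C11–SiMe3; C9/C2 cis on C10=C1, C3/C6 cis on C4=C5 | C[Si](C)(C)C#C[C@H](O)C/C(CO)=C\[C@@H](O[Si](C)(C)C(C)(C)C)C/C(COCc1ccc(OC)cc1)=C\CO[Si](CC)(CC)CC | intermediate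
20 | (2S,8R) 14-TBS ether of 19 (8-OH free) | C[Si](C)(C)C#C[C@H](O)C/C(CO[Si](C)(C)C(C)(C)C)=C\[C@@H](O[Si](C)(C)C(C)(C)C)C/C(COCc1ccc(OC)cc1)=C\CO[Si](CC)(CC)CC | intermediate
21 | (2S,8R) 8-PMB ether of 20 with the silyl alkyne (not isolated) | C[Si](C)(C)C#C[C@H](OCc1ccc(OC)cc1)C/C(CO[Si](C)(C)C(C)(C)C)=C\[C@@H](O[Si](C)(C)C(C)(C)C)C/C(COCc1ccc(OC)cc1)=C\CO[Si](CC)(CC)CC | intermediate
22 | (2S,8R) terminal alkyne: 8-OPMB, 14-OTBS, 2-OTBS, 15-OPMB, 6-OTES | C#C[C@H](OCc1ccc(OC)cc1)C/C(CO[Si](C)(C)C(C)(C)C)=C\[C@@H](O[Si](C)(C)C(C)(C)C)C/C(COCc1ccc(OC)cc1)=C\CO[Si](CC)(CC)CC | intermediate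
23 | (2S,8R) terminal allene C13=C11=C7 with the same ethers | C=C=C[C@H](OCc1ccc(OC)cc1)C/C(CO[Si](C)(C)C(C)(C)C)=C\[C@@H](O[Si](C)(C)C(C)(C)C)C/C(COCc1ccc(OC)cc1)=C\CO[Si](CC)(CC)CC | intermediate
24 | (2S,8R) allenyl enal (C6 aldehyde; C3 cis to C6 on C4=C5) | C=C=C[C@H](OCc1ccc(OC)cc1)C/C(CO[Si](C)(C)C(C)(C)C)=C\[C@@H](O[Si](C)(C)C(C)(C)C)C/C(COCc1ccc(OC)cc1)=C\C=O | intermediate
25 | η3/η1-allylnickel carboxylate, drawn as the η1 nickelalactone, DBU ligands omitted, C7=C11 geometry not fixed (not isolated) | O=C1O[Ni]CC1=C[C@H](OCc2ccc(OC)cc2)C/C(CO[Si](C)(C)C(C)(C)C)=C\[C@@H](O[Si](C)(C)C(C)(C)C)C/C(COCc2ccc(OC)cc2)=C\C=O | intermediate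
26 | (2S,6R,7S,8R) seco acid: ten-membered carbocycle with 6-OH and 7-(1-carboxyvinyl), 6,7-anti (not isolated) | C=C(C(=O)O)[C@@H]1[C@H](OCc2ccc(OC)cc2)C/C(CO[Si](C)(C)C(C)(C)C)=C\[C@@H](O[Si](C)(C)C(C)(C)C)C/C(COCc2ccc(OC)cc2)=C\[C@H]1O | intermediate
27 | (2S,6R,7R,8R)-8,15-bis[(4-methoxybenzyl)oxy]-2,14-bis[(tert-butyldimethylsilyl)oxy] trans-fused 6,12-olide | C=C1C(=O)O[C@@H]2/C=C(/COCc3ccc(OC)cc3)C[C@H](O[Si](C)(C)C(C)(C)C)/C=C(/CO[Si](C)(C)C(C)(C)C)C[C@@H](OCc3ccc(OC)cc3)[C@@H]12 | intermediate
28 | (2S,6R,7R,8R) 8,15-diol, 2,14-bis-TBS ether | C=C1C(=O)O[C@@H]2/C=C(/CO)C[C@H](O[Si](C)(C)C(C)(C)C)/C=C(/CO[Si](C)(C)C(C)(C)C)C[C@@H](O)[C@@H]12 | intermediate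
29 | (2S,6R,7R,8R) 15-acetate 8-alcohol, 2,14-bis-TBS ether | C=C1C(=O)O[C@@H]2/C=C(/COC(C)=O)C[C@H](O[Si](C)(C)C(C)(C)C)/C=C(/CO[Si](C)(C)C(C)(C)C)C[C@@H](O)[C@@H]12 | intermediate
30 | (2S,6R,7R,8R) 15-acetate 8-isovalerate, 2,14-bis-TBS ether | C=C1C(=O)O[C@@H]2/C=C(/COC(C)=O)C[C@H](O[Si](C)(C)C(C)(C)C)/C=C(/CO[Si](C)(C)C(C)(C)C)C[C@@H](OC(=O)CC(C)C)[C@@H]12 | intermediate
31 | (2S,6R,7R,8R) 2,14-diol, 15-acetate 8-isovalerate | C=C1C(=O)O[C@@H]2/C=C(/COC(C)=O)C[C@H](O)/C=C(/CO)C[C@@H](OC(=O)CC(C)C)[C@@H]12 | intermediate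
32 | CNP0524123.1 | C=C1C(=O)O[C@@H]2/C=C(/COC(C)=O)C[C@H](O)/C=C(/C=O)C[C@@H](OC(=O)CC(C)C)[C@@H]12 | target

**Step count and risks**

Total step count: 21. Longest linear sequence: 18 steps (steps 1–6 and 10–21); steps 7–9 form the side branch.

Steps most likely to fail:

1. Step 16 (Proposed new method). What may go wrong: oligomerization in place of ten-membered ring closure; protonation of the allylnickel before it adds to the aldehyde; loss of the C8 alkoxide from the allylnickel to give a diene; base-induced E/Z scrambling of the enal; closure through the diastereomeric transition state at C6 or C7. Fallback with known chemistry, setting out from alkyne 22 and coming back at 27: the lithium acetylide of 22 (n-BuLi, THF, −78 °C) is acylated with ClCO2Me to the methyl ynoate F1. Syn-hydroalumination (i-Bu2AlH·NMO, THF, 0 °C) and trapping of the α-aluminated acrylate with formaldehyde gives the (Z)-2-(hydroxymethyl)enoate F2. CBr4/PPh3 turns it into the (E)-2-(bromomethyl)enoate F3, and direct Swern oxidation of the TES ether gives the bromo enal F4. CrCl2 (divalent chromium) in THF at high dilution then effects the intramolecular Nozaki–Hiyama–Kishi-type allylation of the C6 aldehyde, the established way of closing germacranolide ten-membered rings. The chromium alkoxide lactonizes onto the methyl ester to 27; anti addition is expected from the chair transition state of the allylchromium with C8 trans to CH2Cr.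

2. Step 10. What may go wrong: erosion of the E/Z selectivity of the olefination, or base-induced epimerization at C2 of the α-silyloxy aldehyde. Fallback by aldol addition and elimination, setting out from 15 and 10 and coming back at 18: the lithium enolate of 15 (LiN(i-Pr)2, THF, −78 °C) adds to 10 at low temperature to give the aldol adduct F5 (mixture at the two new centres). MsCl/Et3N gives the mesylate F6, and DBU-induced E1cB elimination should give the thermodynamically preferred (E)-alkylidene lactone 18.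

3. Step 21. What may go wrong: loss of primary/secondary selectivity, so that the secondary allylic C2 hydroxyl is oxidized as well. Fallback by protecting-group differentiation, setting out from 30 and coming back at 32: brief treatment with HF·pyridine/pyridine (THF, 0 °C) removes only the primary allylic C14 TBS ether to give the C14 alcohol F7. MnO2 (CH2Cl2) oxidizes it to the 14-oxo enal F8 with O2 still silylated, and HF·pyridine then frees O2 to give 32.

Further compounds
F1 | step 16 | methyl ynoate from 22 (C12 ester on C11, 6-OTES) | COC(=O)C#C[C@H](OCc1ccc(OC)cc1)C/C(CO[Si](C)(C)C(C)(C)C)=C\[C@@H](O[Si](C)(C)C(C)(C)C)C/C(COCc1ccc(OC)cc1)=C\CO[Si](CC)(CC)CC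
F2 | step 16 | (Z)-2-(hydroxymethyl)enoate (ester cis to C8) | COC(=O)/C(CO)=C\[C@H](OCc1ccc(OC)cc1)C/C(CO[Si](C)(C)C(C)(C)C)=C\[C@@H](O[Si](C)(C)C(C)(C)C)C/C(COCc1ccc(OC)cc1)=C\CO[Si](CC)(CC)CC
F3 | step 16 | (E)-2-(bromomethyl)enoate (6-OTES) | COC(=O)/C(CBr)=C\[C@H](OCc1ccc(OC)cc1)C/C(CO[Si](C)(C)C(C)(C)C)=C\[C@@H](O[Si](C)(C)C(C)(C)C)C/C(COCc1ccc(OC)cc1)=C\CO[Si](CC)(CC)CC
F4 | step 16 | bromo enal (C6 aldehyde) | COC(=O)/C(CBr)=C\[C@H](OCc1ccc(OC)cc1)C/C(CO[Si](C)(C)C(C)(C)C)=C\[C@@H](O[Si](C)(C)C(C)(C)C)C/C(COCc1ccc(OC)cc1)=C\C=O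
F5 | step 10 | aldol adduct of 15 and 10 (mixture at C10 and C1) | O=C1O[C@@H](C#C[Si](C)(C)C)CC1C(O)[C@@H](O[Si](C)(C)C(C)(C)C)C/C(COCc2ccc(OC)cc2)=C\CO[Si](CC)(CC)CC
F6 | step 10 | mesylate of F5 | O=C1O[C@@H](C#C[Si](C)(C)C)CC1C(OS(C)(=O)=O)[C@@H](O[Si](C)(C)C(C)(C)C)C/C(COCc2ccc(OC)cc2)=C\CO[Si](CC)(CC)CC
F7 | step 21 | C14 alcohol with 2-OTBS (15-acetate 8-isovalerate) | C=C1C(=O)O[C@@H]2/C=C(/COC(C)=O)C[C@H](O[Si](C)(C)C(C)(C)C)/C=C(/CO)C[C@@H](OC(=O)CC(C)C)[C@@H]12
F8 | step 21 | 14-oxo enal with 2-OTBS (15-acetate 8-isovalerate) | C=C1C(=O)O[C@@H]2/C=C(/COC(C)=O)C[C@H](O[Si](C)(C)C(C)(C)C)/C=C(/C=O)C[C@@H](OC(=O)CC(C)C)[C@@H]12
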